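**Retrosynthetic overview**
1. Feature: rings B and C share the C8–C9 bond, and quaternary C8 is bonded to C14, which carries two carbons at the carbonyl level (lactone carbonyl C15 and carbinol carbon C2') beside C13. This is the retron of a Diels–Alder reaction between a 1-oxy diene C9=C11–C12=C13 and an alkylidene malonate C8=C14.
2. Late disconnections: C13=CH2 (methylenation of a C13 ketone); ring E (O–C15 lactonisation) and ring D (C14–C2' aldol) from a C12 side chain attached by C12–C1' alkylation with a lactate-derived allylic bromide, one malonate ester being excised; ring A lactone by Baeyer–Villiger insertion of oxygen between C3 and C4 of a C3 enone.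
3. Key disconnection: C8–C9 and C13–C14, opening rings B and C of tricycle 12 to the ring A triene 11.
4. Triene 11 from (R)-α-ionone: C8=C14 by Knoevenagel condensation, C10–C9 by Claisen rearrangement from a C2 carbinol, C11=C12 by Wittig reaction, then silyl dienol ether formation.
5. Ring order: A (from ionone) → B and C together (step 8) → ring A enlarged to the lactone (step 12) → D and E together (step 20).

Key step: step 8

Numbering: ring A = C1–C5, C10 (C3 = lactone carbonyl, ring oxygen between C3 and C4); ring B = C5–C10; ring C = C8, C9, C11–C14; C15 = lactone carbonyl on C14; C1' (CH2), C2' (C–OH), C3' (CH–O), C4' (CH3) = lactate-derived unit of rings D and E. α is the face of H-9; β is the face of the C8, C10 and C12 methyl groups.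
Assumption: (R)-α-ionone is taken as purchasable in high enantiomeric purity; every other stereocenter derives from it or from methyl (R)-lactate.

**Route**

Step 1
Reactants: 1 (R)-α-ionone
Product: 2 (R)-dihydro-α-ionone, 4-[(1R)-2,6,6-trimethylcyclohex-2-en-1-yl]butan-2-one
Conditions: [(Ph3P)CuH]6 (0.25 equiv), H2O (2 equiv), benzene, rt
Reagents that add atoms: none
Why: Stryker conjugate reduction with [(Ph3P)CuH]6 should add hydride 1,4 to the enone only, under neutral conditions that leave the ring alkene and the doubly allylic C5 stereocenter untouched.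

Step 2
Reactants: 2 (R)-dihydro-α-ionone; 3 dimethyl malonate
Product: 4 alkylidene malonate, dimethyl 2-{4-[(1R)-2,6,6-trimethylcyclohex-2-en-1-yl]butan-2-ylidene}malonate
Conditions: TiCl4, pyridine, THF, 0 °C → rt
Reagents that add atoms: none
Why: The TiCl4/pyridine Knoevenagel condensation is the standard way to condense ketones with malonates, and the two identical esters leave the tetrasubstituted C8=C14 alkene without a geometry to control.

Step 3
Reactants: 4 alkylidene malonate
Product: 5 ring enone, dimethyl 2-{4-[(1R)-2,6,6-trimethyl-4-oxocyclohex-2-en-1-yl]butan-2-ylidene}malonate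
Conditions: CrO3 (5 mol %), t-BuOOH (70% aq.), CH2Cl2, rt
Reagents that add atoms: tert-butyl hydroperoxide CC(C)(C)OO
Why: Chromium-catalysed allylic oxidation with t-BuOOH, the established conversion of α-ionone rings into their 3-oxo derivatives, should attack the only allylic CH2 of the electron-rich ring alkene (C2) and spare the electron-poor alkylidene malonate.

Step 4
Reactants: 5 ring enone
Product: 6 trans allylic alcohol, dimethyl 2-{4-[(1R,4R)-4-hydroxy-2,6,6-trimethylcyclohex-2-en-1-yl]butan-2-ylidene}malonate (C2 hydroxyl trans to the C5 side chain)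
Conditions: (S)-Me-CBS (20 mol %), catecholborane, toluene, −78 °C
Reagents that add atoms: none
Why: Corey–Bakshi–Shibata reduction, with the enone double bond read as the large group, should deliver hydride under catalyst control to give the (2R)-carbinol (hydroxyl trans to the C5 chain), and any cis isomer is a separable diastereomer.

Step 5
Reactants: 6 trans allylic alcohol
Product: 8 ring A aldehyde (C10 bears methyl and CH2CHO; CH2CHO trans to the C5 side chain; C1=C2), via vinyl ether 7 (not isolated)
Conditions: Pd(OCOCF3)2 (2 mol %), 4,7-diphenyl-1,10-phenanthroline (2 mol %), Et3N (cat.), butyl vinyl ether, 75 °C; evaporate; toluene, 185 °C, sealed tube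
Reagents that add atoms: butyl vinyl ether C=COCCCC
Why: Transfer vinylation followed by Claisen rearrangement, which is suprafacial, so the C2–O configuration is relayed to C10 and the C9–C11 unit enters on the face away from the C5 chain while C1=C2 is created.

Step 6
Reactants: 8 ring A aldehyde; 9 2-(triphenylphosphoranylidene)propanal
Product: 10 enal (C10–CH2–CH=C(CH3)–CHO, E)
Conditions: toluene, 100 °C
Reagents that add atoms: none
Why: Wittig reaction with the stabilised formyl ylide should give the (E)-2-methyl enal and stop after one homologation, since the conjugated α-branched product is far less reactive than the starting aldehyde.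

Step 7
Reactants: 10 enal
Product: 11 ring A triene malonate, (1E,3E)-silyl dienol ether C9=C11–C12(CH3)=C13–OTBS on C10
Conditions: TBSOTf, Et3N, CH2Cl2, −78 → 0 °C
Reagents that add atoms: tert-butyldimethylsilyl triflate CC(C)(C)[Si](C)(C)OS(=O)(=O)C(F)(F)F
Why: Soft γ-enolisation (O-silylation of the aldehyde, then deprotonation at C9) should give the (1E,3E)-1-silyloxy diene from the s-trans enal, the aldehyde being silylated far faster than the malonate esters.

Step 8
Reactants: 11 ring A triene malonate
Product: 12 tricyclic A–B–C geminal diester (C11=C12, C13–OTBS β, trans-fused B/C)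
Conditions: toluene (0.01 M), BHT (cat.), sealed tube, 180 °C
Reagents that add atoms: none
Why: Thermal intramolecular Diels–Alder reaction of a 1,7,9-decatriene (closest type: terminally activated decatrienes giving trans-decalins), concerted but asynchronous, with C8–C9 leading because C9 is the nucleophilic end of the 1-silyloxy diene and C8 the electrophilic carbon of the alkylidene malonate. Ring C closes as the cycloaddition ring (C8–C9 and C13–C14) and ring B as the fused ring through the tether C10–C5–C6–C7 in a chair anchored by the trans-diequatorial attachment of both arms to ring A. C9 is set by this chair (H-9 axial, anti to the C10 methyl) and C8 by the dienophile placing its small methyl axial and the C(CO2Me)2 terminus equatorial, away from the axial C10 methyl, which gives the trans B/C fusion; C13 follows from the E enol ether and is erased in step 10. The step needs one regiochemistry and one facial pairing: the first is fixed by the tether and matched by the electronics, the second by the chair, while the geminal esters remove any endo/exo or alkene-geometry question and are too poor as heterodienes for an oxa-Diels–Alder path. If C9 emerged epimeric, the C13 enone 14 would allow correction by vinylogous enolisation.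

Step 9
Reactants: 12 tricyclic A–B–C geminal diester
Product: 13 C13 allylic alcohol
Conditions: HF·pyridine, THF, 0 °C → rt
Reagents that add atoms: none
Why: Acidic fluoride desilylation avoids the free alkoxide that could expel the malonate by retro-aldol cleavage.

Step 10
Reactants: 13 C13 allylic alcohol
Product: 14 ring C enone (C13 ketone, C11=C12)
Conditions: Dess–Martin periodinane, CH2Cl2, rt
Reagents that add atoms: none
Why: Dess–Martin oxidation should convert the hindered allylic carbinol into the enone under near-neutral conditions.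

Step 11
Reactants: 14 ring C enone
Product: 16 bis-enone (C1=C2–C3=O in ring A, C13 enone in ring C), via allylic alcohol 15 (not isolated)
Conditions: SeO2 (0.5 equiv), t-BuOOH, CH2Cl2, rt; filter, concentrate; Dess–Martin periodinane, CH2Cl2, rt
Reagents that add atoms: selenium dioxide O=[Se]=O (oxygen carrier) and tert-butyl hydroperoxide CC(C)(C)OO (terminal oxygen source)
Why: Selenium dioxide allylic oxidation runs by ene reaction and [2,3] shift, so oxygen should arrive at C3 without transposing C1=C2; ring A holds the only electron-rich alkene with an allylic hydrogen, and Dess–Martin oxidation then gives the enone.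

Step 12
Reactants: 16 bis-enone
Product: 17 ring A enoate lactone with ring C enone
Conditions: m-CPBA, CH2Cl2, rt → 40 °C
Reagents that add atoms: 3-chloroperbenzoic acid O=C(OO)c1cccc(Cl)c1
Why: Baeyer–Villiger oxidation of the C3 enone, in which tertiary C4 should migrate in preference to vinylic C2 to give the seven-membered enoate lactone; the C13 enone is shielded by quaternary C14 and offers only an ester-laden or a vinylic carbon for migration, and both alkenes are electron-poor.

Step 13
Reactants: 17 ring A enoate lactone with ring C enone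
Product: 18 C13 ketone with saturated ring C (C12 epimers; ring A lactone intact)
Conditions: [(Ph3P)CuH]6 (0.25 equiv), H2O (2 equiv), benzene/THF, rt
Reagents that add atoms: none
Why: Stryker conjugate reduction with [(Ph3P)CuH]6 should discriminate the enone from the hindered enoate lactone; the C12 configuration is unimportant because C12 is deprotonated in step 17.

Step 14
Reactants: 19 methyl (R)-lactate
Product: 20 methyl (R)-2-(tert-butyldimethylsilyloxy)propanoate
Conditions: TBSCl, imidazole, DMF, rt
Reagents that add atoms: tert-butyldimethylsilyl chloride CC(C)(C)[Si](C)(C)Cl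
Why: Standard silylation of a secondary alcohol, in which the stereocenter is not involved.

Step 15
Reactants: 20 methyl (R)-2-(tert-butyldimethylsilyloxy)propanoate
Product: 22 allylsilane (R)-CH2=C(CH2SiMe3)–CH(CH3)OTBS, via carbinol 21 (not isolated)
Conditions: Me3SiCH2MgCl, CeCl3, THF, −78 °C → rt; then silica gel, CH2Cl2, rt
Reagents that add atoms: (trimethylsilyl)methylmagnesium chloride C[Si](C)(C)C[Mg]Cl
Why: The weakly basic organocerium reagent should add twice to the ester without enolising it, and Peterson elimination of the bis(silylmethyl) carbinol gives the 2-substituted allylsilane.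

Step 16
Reactants: 22 allylsilane
Product: 23 allylic bromide (R)-CH2=C(CH2Br)–CH(CH3)OTBS
Conditions: NBS, CH2Cl2, −78 → −20 °C
Reagents that add atoms: N-bromosuccinimide O=C1CCC(=O)N1Br
Why: Electrophilic bromodesilylation of the allylsilane (SE2') should give the allylic bromide, and the product is the same whichever terminus is brominated.

Step 17
Reactants: 18 C13 ketone with saturated ring C; 23 allylic bromide
Product: 25 C12-alkylated diester (C12: β methyl and α CH2–C(=CH2)–CH(CH3)OTBS), via potassium enolate 24 (not isolated)
Conditions: KN(SiMe3)2, THF, −78 °C; then 23, −78 → 0 °C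
Reagents that add atoms: none
Why: Enolate alkylation in which the geminal esters block C14 so that only C12 can be deprotonated, and the allylic bromide should enter axially on the α face, anti to the axial C8 methyl across ring C, which sets the C12 quaternary center.

Step 18
Reactants: 25 C12-alkylated diester
Product: 26 C14 β-keto ester (C14 epimers)
Conditions: LiCl, H2O, DMSO, 135 °C
Reagents that add atoms: none
Why: Krapcho demethoxycarbonylation, in which chloride demethylates one ester and the β-keto carboxylate loses CO2; the ring A lactone is a tertiary alkyl ester and should be inert to chloride.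

Step 19
Reactants: 26 C14 β-keto ester
Product: 28 C2' ketone (side chain CH2–CO–CH(CH3)OTBS on C12), via diol 27 (not isolated)
Conditions: OsO4 (2 mol %), NMO, acetone/H2O, rt; then NaIO4, THF/H2O, rt
Reagents that add atoms: N-methylmorpholine N-oxide C[N+]1([O-])CCOCC1 and water O (oxygen delivered through the osmate ester)
Why: Upjohn dihydroxylation followed by periodate cleavage (Lemieux–Johnson sequence), in which OsO4 should select the electron-rich 1,1-disubstituted alkene over the electron-poor C1=C2 of the enoate lactone.

Step 20
Reactants: 28 C2' ketone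
Product: 30 pentacyclic C13 ketone (rings A–E complete), via hydroxy ketone 29 (not isolated)
Conditions: HF·pyridine, THF, 0 °C → rt; then DBU (0.2 equiv), CH2Cl2, rt
Reagents that add atoms: none
Why: Desilylation frees the C3' hydroxyl, then intramolecular aldol addition of the C14 β-keto ester to the C2' ketone closes ring D across the α face (C12 and C14 axial) and lactonisation onto C15 closes ring E; only the C2' epimer with C3' exo can lactonise and the aldol is reversible, so C14 and C2' should be funnelled to the required configuration while C3' stays as set in lactate.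

Step 21
Reactants: 30 pentacyclic C13 ketone
Product: 31 target
Conditions: Zn, CH2Br2, TiCl4, THF/CH2Cl2, 0 °C → rt
Reagents that add atoms: dibromomethane BrCBr
Why: Takai–Lombardo methylenation is non-basic and selective for ketones over lactones, and should convert the C13 carbonyl flanked by two quaternary carbons into the exocyclic methylene.

**Compound list**
1 | (R)-α-ionone | CC1=CCCC(C)(C)[C@H]1/C=C/C(C)=O | starting material
2 | (R)-dihydro-α-ionone | CC1=CCCC(C)(C)[C@H]1CCC(C)=O | intermediate
3 | dimethyl malonate | COC(=O)CC(=O)OC | starting material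
4 | alkylidene malonate, dimethyl 2-{4-[(1R)-2,6,6-trimethylcyclohex-2-en-1-yl]butan-2-ylidene}malonate | CC1=CCCC(C)(C)[C@H]1CCC(C)=C(C(=O)OC)C(=O)OC | intermediate
5 | ring enone (C2 ketone, C1=C10) | CC1=CC(=O)CC(C)(C)[C@H]1CCC(C)=C(C(=O)OC)C(=O)OC | intermediate
6 | trans allylic alcohol (1R,4R; C2–OH trans to C5 chain) | CC1=C[C@H](O)CC(C)(C)[C@H]1CCC(C)=C(C(=O)OC)C(=O)OC | intermediate
7 | vinyl ether of 6 | CC1=C[C@H](OC=C)CC(C)(C)[C@H]1CCC(C)=C(C(=O)OC)C(=O)OC | intermediate
8 | ring A aldehyde (C10: CH3 and CH2CHO, the latter trans to the C5 chain; C1=C2) | COC(=O)C(C(=O)OC)=C(C)CC[C@H]1[C@](C)(CC=O)C=CCC1(C)C | intermediate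
9 | 2-(triphenylphosphoranylidene)propanal | CC(C=O)=P(c1ccccc1)(c1ccccc1)c1ccccc1 | starting material
10 | (E)-enal (C10–CH2–CH=C(CH3)–CHO) | COC(=O)C(C(=O)OC)=C(C)CC[C@H]1[C@](C)(C/C=C(\C)C=O)C=CCC1(C)C | intermediate
11 | ring A triene malonate, (1E,3E)-silyl dienol ether | COC(=O)C(C(=O)OC)=C(C)CC[C@H]1[C@](C)(/C=C/C(C)=C/O[Si](C)(C)C(C)(C)C)C=CCC1(C)C | intermediate
12 | tricyclic A–B–C geminal diester, C13–OTBS | CC1=C[C@H]3[C@]4(C)C=CCC(C)(C)[C@H]4CC[C@]3(C)C(C(=O)OC)(C(=O)OC)[C@H]1O[Si](C)(C)C(C)(C)C | intermediate
13 | C13 allylic alcohol | CC1=C[C@H]3[C@]4(C)C=CCC(C)(C)[C@H]4CC[C@]3(C)C(C(=O)OC)(C(=O)OC)[C@H]1O | intermediate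
14 | ring C enone (C13=O, C11=C12) | O=C1C(C)=C[C@H]3[C@]4(C)C=CCC(C)(C)[C@H]4CC[C@]3(C)C1(C(=O)OC)C(=O)OC | intermediate
15 | C3 allylic alcohol (C3 epimers) | O=C1C(C)=C[C@H]3[C@]4(C)C=CC(O)C(C)(C)[C@H]4CC[C@]3(C)C1(C(=O)OC)C(=O)OC | intermediate
16 | bis-enone (C3 and C13 enones) | O=C1C(C)=C[C@H]3[C@]4(C)C=CC(=O)C(C)(C)[C@H]4CC[C@]3(C)C1(C(=O)OC)C(=O)OC | intermediate
17 | ring A enoate lactone, ring C enone | O=C1C(C)=C[C@H]3[C@]4(C)C=CC(=O)OC(C)(C)[C@H]4CC[C@]3(C)C1(C(=O)OC)C(=O)OC | intermediate
18 | ring A lactone, C13 ketone, saturated ring C (C12 epimers) | O=C1C(C)C[C@H]3[C@]4(C)C=CC(=O)OC(C)(C)[C@H]4CC[C@]3(C)C1(C(=O)OC)C(=O)OC | intermediate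
19 | methyl (R)-lactate | COC(=O)[C@@H](C)O | starting material
20 | methyl (R)-2-(tert-butyldimethylsilyloxy)propanoate | COC(=O)[C@@H](C)O[Si](C)(C)C(C)(C)C | intermediate
21 | bis(trimethylsilylmethyl) carbinol | C[Si](C)(C)CC(O)(C[Si](C)(C)C)[C@@H](C)O[Si](C)(C)C(C)(C)C | intermediate
22 | allylsilane (R)-CH2=C(CH2SiMe3)CH(CH3)OTBS | C=C(C[Si](C)(C)C)[C@@H](C)O[Si](C)(C)C(C)(C)C | intermediate
23 | allylic bromide (R)-CH2=C(CH2Br)CH(CH3)OTBS | C=C(CBr)[C@@H](C)O[Si](C)(C)C(C)(C)C | intermediate
24 | potassium enolate of 18 (C12=C13) | [K+].[O-]C1=C(C)C[C@H]3[C@]4(C)C=CC(=O)OC(C)(C)[C@H]4CC[C@]3(C)C1(C(=O)OC)C(=O)OC | intermediate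
25 | C12-alkylated diester (side chain α, methyl β) | O=C1[C@@](CC(=C)[C@@H](C)O[Si](C)(C)C(C)(C)C)(C)C[C@H]3[C@]4(C)C=CC(=O)OC(C)(C)[C@H]4CC[C@]3(C)C1(C(=O)OC)C(=O)OC | intermediate
26 | C14 β-keto ester (C14 epimers) | O=C1[C@@](CC(=C)[C@@H](C)O[Si](C)(C)C(C)(C)C)(C)C[C@H]3[C@]4(C)C=CC(=O)OC(C)(C)[C@H]4CC[C@]3(C)C1C(=O)OC | intermediate
27 | diol (C2' and C14 epimers) | O=C1[C@@](CC(O)(CO)[C@@H](C)O[Si](C)(C)C(C)(C)C)(C)C[C@H]3[C@]4(C)C=CC(=O)OC(C)(C)[C@H]4CC[C@]3(C)C1C(=O)OC | intermediate
28 | C2' ketone (C14 epimers) | O=C1[C@@](CC(=O)[C@@H](C)O[Si](C)(C)C(C)(C)C)(C)C[C@H]3[C@]4(C)C=CC(=O)OC(C)(C)[C@H]4CC[C@]3(C)C1C(=O)OC | intermediate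
29 | hydroxy ketone (C14 epimers) | O=C1[C@@](CC(=O)[C@@H](C)O)(C)C[C@H]3[C@]4(C)C=CC(=O)OC(C)(C)[C@H]4CC[C@]3(C)C1C(=O)OC | intermediate
30 | pentacyclic C13 ketone | O=C1[C@@]2(C)C[C@H]3[C@]4(C)C=CC(=O)OC(C)(C)[C@H]4CC[C@]3(C)[C@@]13C(=O)O[C@H](C)[C@@]3(O)C2 | intermediate
31 | target | C=C1[C@@]2(C)C[C@H]3[C@]4(C)C=CC(=O)OC(C)(C)[C@H]4CC[C@]3(C)[C@@]13C(=O)O[C@H](C)[C@@]3(O)C2 | target

Total step count: 21 (18 in the main line, 3 for bromide 23). Longest linear sequence: 18 steps (steps 1–13 and 17–21).

**Steps most likely to fail**

Step 8. The cycloaddition may not take place because the C8–C9 bond has to form between a fully substituted dienophile carbon and a diene terminus next to quaternary C10, or the silyl dienol ether may decompose before closure. The fallback makes the same two bonds one after the other and sets out from 11. Me2AlCl in CH2Cl2 at −78 °C should trigger an intramolecular vinylogous Mukaiyama–Michael addition of C9 to C8 through the same chair, and aqueous work-up gives the bicyclic enal malonate F1 with either C11=C12 geometry. Conjugate reduction with [(Ph3P)CuH]6 removes the geometry question and gives the saturated aldehyde F2. Soft enolisation of the malonate (MgBr2·OEt2, Et3N) closes ring C by intramolecular aldol addition to the C13 carbinol F3. Dess–Martin oxidation gives the saturated C13 ketone F4, and dehydrogenation with IBX in DMSO at 70 °C reinstalls C11=C12, which brings the material back to the route at 14.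

Step 17. C-alkylation at the congested tetrasubstituted enolate may be slow, may give way to O-alkylation, or may occur on the wrong face. The fallback sets out from 18 and 23 and uses a sigmatropic transfer in place of the SN2 step. Enolate 24 is O-allylated on purpose (KN(SiMe3)2, 18-crown-6, DMPU) to the allyl enol ether F5. Claisen rearrangement in toluene at 150 °C then moves the allyl group from oxygen to C12 through a chair on the α face and comes back to the route at 25.

Step 21. The carbonyl between two quaternary carbons may not react with the bulky titanium–zinc carbenoid, or the Lewis acidic medium may damage the β-hydroxy ketone. The fallback sets out from 30 and is a two-step Peterson olefination. The small, weakly basic cerium reagent from Me3SiCH2MgCl and CeCl3 adds to C13 at −78 °C to give the β-hydroxysilane F6. Treatment with HF·pyridine eliminates toward the new carbon only, because C12 and C14 are quaternary, and comes back to the route at 31.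

Further compounds
F1 | step 8 | bicyclic enal malonate (C9–CH=C(CH3)–CHO, C8–CH(CO2Me)2) | O=CC(C)=C[C@H]1[C@]2(C)C=CCC(C)(C)[C@H]2CC[C@]1(C)C(C(=O)OC)C(=O)OC
F2 | step 8 | bicyclic saturated aldehyde malonate | O=CC(C)C[C@H]1[C@]2(C)C=CCC(C)(C)[C@H]2CC[C@]1(C)C(C(=O)OC)C(=O)OC
F3 | step 8 | tricyclic C13 carbinol geminal diester | OC1C(C)C[C@H]3[C@]4(C)C=CCC(C)(C)[C@H]4CC[C@]3(C)C1(C(=O)OC)C(=O)OC
F4 | step 8 | tricyclic saturated C13 ketone geminal diester | O=C1C(C)C[C@H]3[C@]4(C)C=CCC(C)(C)[C@H]4CC[C@]3(C)C1(C(=O)OC)C(=O)OC
F5 | step 17 | allyl enol ether of 18 | C=C(COC1=C(C)C[C@H]3[C@]4(C)C=CC(=O)OC(C)(C)[C@H]4CC[C@]3(C)C1(C(=O)OC)C(=O)OC)[C@@H](C)O[Si](C)(C)C(C)(C)C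
F6 | step 21 | C13 β-hydroxysilane (C13 carbinol bearing CH2SiMe3) | C[Si](C)(C)CC1(O)[C@@]2(C)C[C@H]3[C@]4(C)C=CC(=O)OC(C)(C)[C@H]4CC[C@]3(C)[C@@]13C(=O)O[C@H](C)[C@@]3(O)C2
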